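Locants (flavanone numbering): unit 1 = benzo ring A, pyranone ring C (O1, C2, C3, C4, C4a, C8a), anisyl ring B (C1'–C6'); unit 2 = benzo ring D, pyranone ring F (O1'', C2''–C4'', C4a'', C8a''), hydroxyphenyl ring E; biaryl bond C3'–C6''; both centres are (S).
Feature used: ring D is a phloroglucinol ring whose biaryl carbon C6'' lies between C5''–OH and C7''–OMe, with a third, differently substituted oxygen at C8a''. This O–aryl–O triad is built as a new arene on ring B, so that no metalation or coupling is needed at the flanked C6''.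
Retro: rings C and F are opened at O1–C2 and O1''–C2'' (double oxa-Michael) to a bis(2'-hydroxychalcone); two Claisen–Schmidt cuts give a ring A acetophenone, a ring E aldehyde and a ring B–ring D core with an acetyl at C4a'' and a masked aldehyde at C1'. The acetyl is removed by directed metalation, and ring D is cut across C5''–C6'' and C7''–C8'' into 3-benzyloxycyclobutenone and a ring B methoxyalkyne, made from the ring B iodide by Negishi alkynylation.
Ring order forward: ring B (bought) → ring D (benzannulation) → rings E and A attached as chalcones → rings F and C closed together under one chiral catalyst → removal of three MOM groups.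

Key step: step 5

Assumption: step 13 is written for the thiourea pseudo-enantiomer that delivers the phenol to the Si face of each chalcone β-carbon, giving (S); the sense of induction is to be established on a model chalcone.

Step 1
Reactants: 1 3-iodo-4-methoxybenzaldehyde
Product: 2 2-(3-iodo-4-methoxyphenyl)-1,3-dioxolane
Conditions: ethylene glycol, p-TsOH (cat.), toluene, reflux, Dean–Stark
Reagents that add atoms: ethylene glycol, OCCO
Why: Acid-catalysed acetalisation with azeotropic removal of water masks the aldehyde against the organolithium and hydroxide steps that follow.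

Step 2
Reactants: 3 trichloroethylene
Product: 5 (E)-1,2-dichloro-1-methoxyethene, via dichloroacetylene 4 (not isolated)
Conditions: KOMe, MeOH (cat.), THF, −40 °C to rt; distilled at reduced pressure
Reagents that add atoms: potassium methoxide, C[O-].[K+]
Why: Methoxide-induced dehydrochlorination of trichloroethylene gives dichloroacetylene, which is trapped at once by anti addition of methoxide and protonation (the dichlorovinyl ether entry to alkynyl ethers), so the hazardous alkyne 4 never accumulates.

Step 3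
Reactants: 5 (E)-1,2-dichloro-1-methoxyethene; 2 2-(3-iodo-4-methoxyphenyl)-1,3-dioxolane
Product: 9 2-[4-methoxy-3-(methoxyethynyl)phenyl]-1,3-dioxolane, via chloro(methoxy)ethyne 6 (not isolated), via lithium methoxyacetylide 7 (not isolated), via (methoxyethynyl)zinc chloride 8 (not isolated)
Conditions: 5, n-BuLi (2.0 equiv), THF, −78 to −40 °C; ZnCl2, −40 to 0 °C; then 2, Pd(PPh3)4 (5 mol%), rt; chromatography on Et3N-deactivated silica
Reagents that add atoms: none
Why: Loss of HCl and chlorine–lithium exchange turn 5 into the lithium alkoxyacetylide, and transmetalation to zinc followed by Negishi alkynylation of the aryl iodide (oxidative addition to zerovalent palladium, transmetalation, reductive elimination) gives the aryl ynol ether under non-acidic conditions that the acetal and the hydrolysis-prone C≡C–OMe unit tolerate.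

Step 4
Reactants: 10 3-ethoxycyclobut-2-en-1-one; 11 benzyl alcohol
Product: 12 3-(benzyloxy)cyclobut-2-en-1-one
Conditions: BnOH (3 equiv), p-TsOH (cat.), toluene, 45 °C, reduced pressure (EtOH stripped)
Reagents that add atoms: none
Why: Acid-catalysed transetherification of the vinylogous ester (addition–elimination at C3 through the protonated, alkoxy-stabilised enone) is driven by removal of ethanol and installs an oxygen substituent that hydrogenolysis can remove later.

Step 5
Reactants: 12 3-(benzyloxy)cyclobut-2-en-1-one; 9 2-[4-methoxy-3-(methoxyethynyl)phenyl]-1,3-dioxolane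
Product: 17 5-(benzyloxy)-2-[5-(1,3-dioxolan-2-yl)-2-methoxyphenyl]-3-methoxyphenol, via vinylketene 13 (not isolated), via vinylcyclobutenone 14 (not isolated), via dienylketene 15 (not isolated), via cyclohexadienone 16 (not isolated)
Conditions: 12 (1.3 equiv), toluene (0.3 M), sealed tube, Ar, 80 °C then 110 °C; then K2CO3, MeOH, rt (cleaves any phenol ester formed by ketene capture)
Reagents that add atoms: none
Why: Heating opens cyclobutenone 12 in a 4π electrocyclic cleavage to vinylketene 13, whose electrophilic carbonyl carbon is joined to the aryl-bearing, electron-rich carbon of ynol ether 9 in a [2+2] cycloaddition (C5''–C6'' and C7''–C8'' formed), and the resulting 4-vinylcyclobutenone 14 opens again to dienylketene 15. Ring D is then closed by a thermal 6π electrocyclisation of 15 that rejoins C4a'' to C5'', and dienone 16 tautomerises to phenol 17. The closest known reaction is the Danheiser benzannulation of cyclobutenones with alkoxyalkynes to resorcinol monoethers; the combination of an aryl-substituted ynol ether with a 3-alkoxycyclobutenone has no direct precedent, so the risk of the route is concentrated here. No stereocentre is formed. The only selectivity needed is the orientation of the ketene–alkyne union, and the polarisation of the ynol ether secures it (oxygen lone-pair donation makes the aryl-bearing carbon the nucleophile), so the ketene oxygen becomes C5''–OH beside ring B, the methoxyl sits on C7'' beside C8''–H and the benzyloxy group ends on C8a''; a direct [4+2] union of 13 and 9 would give the same arene. The methyl ynol ether has no β-hydrogen and so cannot fragment to a ketene by retro-ene loss of an alkene at these temperatures.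

Step 6
Reactants: 17 5-(benzyloxy)-2-[5-(1,3-dioxolan-2-yl)-2-methoxyphenyl]-3-methoxyphenol
Product: 18 2-[3-[4-(benzyloxy)-2-methoxy-6-(methoxymethoxy)phenyl]-4-methoxyphenyl]-1,3-dioxolane
Conditions: MOMCl, K2CO3, DMF, 0 °C to rt
Reagents that add atoms: chloromethyl methyl ether, COCCl
Why: O-Alkylation of the only phenol caps C5''–OH, so that later only the C8a'' oxygen can close ring F (closure through the C5'' oxygen would give the isomeric 8-aryl flavanone), and the MOM ether also serves as the directing group for step 7.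

Step 7
Reactants: 18 2-[3-[4-(benzyloxy)-2-methoxy-6-(methoxymethoxy)phenyl]-4-methoxyphenyl]-1,3-dioxolane
Product: 21 1-[6-(benzyloxy)-3-[5-(1,3-dioxolan-2-yl)-2-methoxyphenyl]-4-methoxy-2-(methoxymethoxy)phenyl]ethan-1-one, via aryllithium 19 (not isolated), via lithium aminal alkoxide 20 (not isolated)
Conditions: n-BuLi (1.2 equiv), THF, 0 °C; MeC(O)N(OMe)Me, −78 °C to rt; H2O
Reagents that add atoms: N-methoxy-N-methylacetamide, CC(=O)N(C)OC
Why: Directed ortho-metalation should occur at C4a'', the ring position flanked by the strongly directing OMOM group (its other ortho position C6'' is blocked) and the benzyloxy oxygen, and the aryllithium is acylated by the Weinreb amide through a chelated tetrahedral adduct that releases the methyl ketone only on quench; this base-only acylation is chosen because Lewis-acid Fries conditions would strip the dioxolane and the benzyl ether.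

Step 8
Reactants: 21 1-[6-(benzyloxy)-3-[5-(1,3-dioxolan-2-yl)-2-methoxyphenyl]-4-methoxy-2-(methoxymethoxy)phenyl]ethan-1-one
Product: 22 1-[3-[5-(1,3-dioxolan-2-yl)-2-methoxyphenyl]-6-hydroxy-4-methoxy-2-(methoxymethoxy)phenyl]ethan-1-one
Conditions: H2 (1 atm), Pd/C, EtOAc, rt
Reagents that add atoms: none
Why: Hydrogenolysis of the benzyl ether frees C8a''–OH as a chelated ortho-hydroxy ketone, while the MOM ether, the acetal and the hindered aryl ketone are left alone under neutral conditions.

Step 9
Reactants: 22 1-[3-[5-(1,3-dioxolan-2-yl)-2-methoxyphenyl]-6-hydroxy-4-methoxy-2-(methoxymethoxy)phenyl]ethan-1-one; 23 4-(methoxymethoxy)benzaldehyde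
Product: 24 (E)-1-[3-[5-(1,3-dioxolan-2-yl)-2-methoxyphenyl]-6-hydroxy-4-methoxy-2-(methoxymethoxy)phenyl]-3-[4-(methoxymethoxy)phenyl]prop-2-en-1-one
Conditions: KOH, EtOH/H2O, rt; cold neutralisation (NH4Cl)
Reagents that add atoms: none
Why: Claisen–Schmidt condensation of the methyl ketone enolate with the non-enolisable aldehyde and dehydration gives the (E)-chalcone, which rests as its phenoxide and does not cyclise, while the acetal keeps the ring B aldehyde out of play.

Step 10
Reactants: 24 (E)-1-[3-[5-(1,3-dioxolan-2-yl)-2-methoxyphenyl]-6-hydroxy-4-methoxy-2-(methoxymethoxy)phenyl]-3-[4-(methoxymethoxy)phenyl]prop-2-en-1-one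
Product: 25 3-[4-hydroxy-6-methoxy-2-(methoxymethoxy)-3-[(E)-3-[4-(methoxymethoxy)phenyl]prop-2-enoyl]phenyl]-4-methoxybenzaldehyde
Conditions: PPTS, acetone/H2O, 50 °C
Reagents that add atoms: water, O
Why: Mild acid hydrolysis cleaves the dioxolane of the electron-rich benzaldehyde far faster than the aryl MOM ethers, and any flavanone formed prematurely is reopened to the chalcone phenoxide under the hydroxide conditions of step 12.

Step 11
Reactants: 26 1-(2,6-dihydroxy-4-methoxyphenyl)ethan-1-one
Product: 27 1-[2-hydroxy-4-methoxy-6-(methoxymethoxy)phenyl]ethan-1-one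
Conditions: MOMCl (1.1 equiv), K2CO3, acetone, 0 °C to rt
Reagents that add atoms: chloromethyl methyl ether, COCCl
Why: O-Alkylation should stop after one hydroxyl because the remaining one is held in a hydrogen bond to the ketone, which gives the ring A partner with one free and one masked phenol.

Step 12
Reactants: 25 3-[4-hydroxy-6-methoxy-2-(methoxymethoxy)-3-[(E)-3-[4-(methoxymethoxy)phenyl]prop-2-enoyl]phenyl]-4-methoxybenzaldehyde; 27 1-[2-hydroxy-4-methoxy-6-(methoxymethoxy)phenyl]ethan-1-one
Product: 28 (E)-1-[2-hydroxy-4-methoxy-6-(methoxymethoxy)phenyl]-3-[3-[4-hydroxy-6-methoxy-2-(methoxymethoxy)-3-[(E)-3-[4-(methoxymethoxy)phenyl]prop-2-enoyl]phenyl]-4-methoxyphenyl]prop-2-en-1-one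
Conditions: 27 (1.5 equiv), KOH, EtOH/H2O, rt; cold neutralisation (NH4Cl)
Reagents that add atoms: none
Why: A second Claisen–Schmidt condensation joins the ring A ketone enolate to the ring B aldehyde; the chalcone already present has no enolisable hydrogen and is deactivated towards conjugate addition as its phenoxide.

Step 13
Reactants: 28 (E)-1-[2-hydroxy-4-methoxy-6-(methoxymethoxy)phenyl]-3-[3-[4-hydroxy-6-methoxy-2-(methoxymethoxy)-3-[(E)-3-[4-(methoxymethoxy)phenyl]prop-2-enoyl]phenyl]-4-methoxyphenyl]prop-2-en-1-one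
Product: 31 (2S)-7-methoxy-2-[4-methoxy-3-[(2S)-7-methoxy-5-(methoxymethoxy)-2-[4-(methoxymethoxy)phenyl]-4-oxochroman-6-yl]phenyl]-5-(methoxymethoxy)chroman-4-one, via ring F closed flavanone 29 (not isolated), via ring C closed flavanone 30 (not isolated)
Conditions: thiourea from 9-amino-9-deoxy-epi-quinidine or 9-amino-9-deoxy-epi-quinine and 3,5-bis(trifluoromethyl)phenyl isothiocyanate (20 mol%, the pseudo-enantiomer that delivers 2S,2''S), toluene, 30 °C
Reagents that add atoms: none
Why: Enantioselective intramolecular oxa-Michael addition of 2'-hydroxychalcones under bifunctional cinchona thiourea catalysis closes rings F and C in one operation: the thiourea hydrogen-bonds the enone carbonyl and the quinuclidine nitrogen deprotonates and guides the phenol to the Si face of each β-carbon, so catalyst control alone sets C2'' and C2 as (S), independently of each other, while the ortho MOM-oxy groups twist each aryl ketone and favour the closed flavanone over the chalcone.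

Step 14
Reactants: 31 (2S)-7-methoxy-2-[4-methoxy-3-[(2S)-7-methoxy-5-(methoxymethoxy)-2-[4-(methoxymethoxy)phenyl]-4-oxochroman-6-yl]phenyl]-5-(methoxymethoxy)chroman-4-one
Product: 32 (2S)-5-hydroxy-2-[3-[(2S)-5-hydroxy-2-(4-hydroxyphenyl)-7-methoxy-4-oxochroman-6-yl]-4-methoxyphenyl]-7-methoxychroman-4-one (CNP0150873.1)
Conditions: HCl (1 M in MeOH), THF, 40 °C
Reagents that add atoms: none
Why: Acid-catalysed acetal exchange to methanol removes all three aryl MOM ethers, the two peri ethers assisted by the C4 and C4'' carbonyls, under conditions in which flavanones should neither ring-open nor epimerise at C2 and C2'' as they would in base.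

Compound list
1 | 3-iodo-4-methoxybenzaldehyde | COc1ccc(C=O)cc1I | starting material
2 | 2-(3-iodo-4-methoxyphenyl)-1,3-dioxolane | COc1ccc(C2OCCO2)cc1I | intermediate
3 | trichloroethylene | ClC=C(Cl)Cl | starting material
4 | dichloroacetylene | ClC#CCl | intermediate
5 | (E)-1,2-dichloro-1-methoxyethene | CO/C(Cl)=C\Cl | intermediate
6 | chloro(methoxy)ethyne | COC#CCl | intermediate
7 | lithium methoxyacetylide | COC#C[Li] | intermediate
8 | (methoxyethynyl)zinc chloride | COC#C[Zn]Cl | intermediate
9 | 2-[4-methoxy-3-(methoxyethynyl)phenyl]-1,3-dioxolane | COC#Cc1cc(C2OCCO2)ccc1OC | intermediate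
10 | 3-ethoxycyclobut-2-en-1-one | CCOC1=CC(=O)C1 | starting material
11 | benzyl alcohol | OCc1ccccc1 | starting material
12 | 3-(benzyloxy)cyclobut-2-en-1-one | O=C1CC(OCc2ccccc2)=C1 | intermediate
13 | 3-(benzyloxy)buta-1,3-dien-1-one (vinylketene) | O=C=CC(=C)OCc1ccccc1 | intermediate
14 | 4-[1-(benzyloxy)ethenyl]-2-[5-(1,3-dioxolan-2-yl)-2-methoxyphenyl]-3-methoxycyclobut-2-en-1-one (racemic) | O=C1C(c2cc(C3OCCO3)ccc2OC)=C(OC)C1C(=C)OCc1ccccc1 | intermediate
15 | 5-(benzyloxy)-2-[5-(1,3-dioxolan-2-yl)-2-methoxyphenyl]-3-methoxyhexa-1,3,5-trien-1-one (ketene and benzyloxyvinyl groups cis on the central double bond) | O=C=C(c1cc(C2OCCO2)ccc1OC)/C(OC)=C\C(=C)OCc1ccccc1 | intermediate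
16 | 5-(benzyloxy)-2-[5-(1,3-dioxolan-2-yl)-2-methoxyphenyl]-3-methoxycyclohexa-2,4-dien-1-one | O=C1CC(OCc2ccccc2)=CC(OC)=C1c1cc(C2OCCO2)ccc1OC | intermediate
17 | 5-(benzyloxy)-2-[5-(1,3-dioxolan-2-yl)-2-methoxyphenyl]-3-methoxyphenol | COc1cc(OCc2ccccc2)cc(O)c1-c1cc(C2OCCO2)ccc1OC | intermediate
18 | 2-[3-[4-(benzyloxy)-2-methoxy-6-(methoxymethoxy)phenyl]-4-methoxyphenyl]-1,3-dioxolane | COCOc1cc(OCc2ccccc2)cc(OC)c1-c1cc(C2OCCO2)ccc1OC | intermediate
19 | [6-(benzyloxy)-3-[5-(1,3-dioxolan-2-yl)-2-methoxyphenyl]-4-methoxy-2-(methoxymethoxy)phenyl]lithium | COCOc1c([Li])c(OCc2ccccc2)cc(OC)c1-c1cc(C2OCCO2)ccc1OC | intermediate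
20 | lithium 1-[6-(benzyloxy)-3-[5-(1,3-dioxolan-2-yl)-2-methoxyphenyl]-4-methoxy-2-(methoxymethoxy)phenyl]-1-[methoxy(methyl)amino]ethan-1-olate | COCOc1c(C(C)(O[Li])N(C)OC)c(OCc2ccccc2)cc(OC)c1-c1cc(C2OCCO2)ccc1OC | intermediate
21 | 1-[6-(benzyloxy)-3-[5-(1,3-dioxolan-2-yl)-2-methoxyphenyl]-4-methoxy-2-(methoxymethoxy)phenyl]ethan-1-one | COCOc1c(C(C)=O)c(OCc2ccccc2)cc(OC)c1-c1cc(C2OCCO2)ccc1OC | intermediate
22 | 1-[3-[5-(1,3-dioxolan-2-yl)-2-methoxyphenyl]-6-hydroxy-4-methoxy-2-(methoxymethoxy)phenyl]ethan-1-one | COCOc1c(C(C)=O)c(O)cc(OC)c1-c1cc(C2OCCO2)ccc1OC | intermediate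
23 | 4-(methoxymethoxy)benzaldehyde | COCOc1ccc(C=O)cc1 | starting material
24 | (E)-1-[3-[5-(1,3-dioxolan-2-yl)-2-methoxyphenyl]-6-hydroxy-4-methoxy-2-(methoxymethoxy)phenyl]-3-[4-(methoxymethoxy)phenyl]prop-2-en-1-one | COCOc1ccc(/C=C/C(=O)c2c(O)cc(OC)c(-c3cc(C4OCCO4)ccc3OC)c2OCOC)cc1 | intermediate
25 | 3-[4-hydroxy-6-methoxy-2-(methoxymethoxy)-3-[(E)-3-[4-(methoxymethoxy)phenyl]prop-2-enoyl]phenyl]-4-methoxybenzaldehyde | COCOc1ccc(/C=C/C(=O)c2c(O)cc(OC)c(-c3cc(C=O)ccc3OC)c2OCOC)cc1 | intermediate
26 | 1-(2,6-dihydroxy-4-methoxyphenyl)ethan-1-one | COc1cc(O)c(C(C)=O)c(O)c1 | starting material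
27 | 1-[2-hydroxy-4-methoxy-6-(methoxymethoxy)phenyl]ethan-1-one | COCOc1cc(OC)cc(O)c1C(C)=O | intermediate
28 | (E)-1-[2-hydroxy-4-methoxy-6-(methoxymethoxy)phenyl]-3-[3-[4-hydroxy-6-methoxy-2-(methoxymethoxy)-3-[(E)-3-[4-(methoxymethoxy)phenyl]prop-2-enoyl]phenyl]-4-methoxyphenyl]prop-2-en-1-one | COCOc1ccc(/C=C/C(=O)c2c(O)cc(OC)c(-c3cc(/C=C/C(=O)c4c(O)cc(OC)cc4OCOC)ccc3OC)c2OCOC)cc1 | intermediate
29 | (2S)-6-[5-[(E)-3-[2-hydroxy-4-methoxy-6-(methoxymethoxy)phenyl]-3-oxoprop-1-enyl]-2-methoxyphenyl]-7-methoxy-5-(methoxymethoxy)-2-[4-(methoxymethoxy)phenyl]chroman-4-one | COCOc1cc(OC)cc(O)c1C(=O)/C=C/c1ccc(OC)c(-c2c(OC)cc3c(c2OCOC)C(=O)C[C@@H](c2ccc(OCOC)cc2)O3)c1 | intermediate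
30 | (2S)-2-[3-[4-hydroxy-6-methoxy-2-(methoxymethoxy)-3-[(E)-3-[4-(methoxymethoxy)phenyl]prop-2-enoyl]phenyl]-4-methoxyphenyl]-7-methoxy-5-(methoxymethoxy)chroman-4-one | COCOc1ccc(/C=C/C(=O)c2c(O)cc(OC)c(-c3cc([C@@H]4CC(=O)c5c(OCOC)cc(OC)cc5O4)ccc3OC)c2OCOC)cc1 | intermediate
31 | (2S)-7-methoxy-2-[4-methoxy-3-[(2S)-7-methoxy-5-(methoxymethoxy)-2-[4-(methoxymethoxy)phenyl]-4-oxochroman-6-yl]phenyl]-5-(methoxymethoxy)chroman-4-one | COc1cc(OCOC)c2c(c1)O[C@H](c1ccc(OC)c(-c3c(OC)cc4c(c3OCOC)C(=O)C[C@@H](c3ccc(OCOC)cc3)O4)c1)CC2=O | intermediate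
32 | (2S)-5-hydroxy-2-[3-[(2S)-5-hydroxy-2-(4-hydroxyphenyl)-7-methoxy-4-oxochroman-6-yl]-4-methoxyphenyl]-7-methoxychroman-4-one | COc1cc(O)c2c(c1)O[C@H](c1ccc(OC)c(-c3c(OC)cc4c(c3O)C(=O)C[C@@H](c3ccc(O)cc3)O4)c1)CC2=O | target

Total step count: 14. Longest linear sequence: 11 steps (1 → 2 → 9 → 17 → 18 → 21 → 22 → 24 → 25 → 28 → 31 → 32; steps 1, 3, 5, 6, 7, 8, 9, 10, 12, 13, 14).

Steps most likely to fail

Step 5. The donor-stabilised cyclobutenone 12 may open too slowly, so that ynol ether 9 decays by hydration or oligomerisation, or ketene 13 dimerises before the [2+2] union. Capture of 13 by the product phenol is undone by the methanolysis in the work-up. The fallback replaces arene construction by cross-coupling; it sets out from 2 and 26 and returns at 21. Miyaura borylation of iodide 2 (bis(pinacolato)diboron, PdCl2(dppf), KOAc, dioxane, 85 °C) should give 2-[5-(1,3-dioxolan-2-yl)-2-methoxyphenyl]-4,4,5,5-tetramethyl-1,3,2-dioxaborolane F1. In parallel, 26 is monobenzylated (BnBr, K2CO3, acetone) to 1-[2-(benzyloxy)-6-hydroxy-4-methoxyphenyl]ethan-1-one F2, iodinated next to the chelated hydroxyl (N-iodosuccinimide, TFA cat., MeCN, 0 °C) to 1-[6-(benzyloxy)-2-hydroxy-3-iodo-4-methoxyphenyl]ethan-1-one F3, and capped (MOMCl, NaH, DMF) as 1-[6-(benzyloxy)-3-iodo-4-methoxy-2-(methoxymethoxy)phenyl]ethan-1-one F4. Suzuki–Miyaura coupling of F1 with F4 (Pd(OAc)2, SPhos, K3PO4, toluene/H2O, 90 °C) should give 21, and the route continues with step 8. The weak points of this detour are the site of iodination (the position between OMe and OBn competes) and a coupling at a carbon with two ortho oxygens.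

Step 13. The thiourea may discriminate the enone faces of these unactivated chalcones only moderately, the second closure may lag, and the basic catalyst can reopen the flavanones and erode selectivity over long reaction times. Because the two centres are set independently, imperfect selectivity would show mainly as the (2S,2''R) and (2R,2''S) diastereomers. The fallback replaces asymmetric catalysis by resolution; it sets out from 28 and returns at 31. Non-selective closure with NaOAc in refluxing EtOH should give 7-methoxy-2-[4-methoxy-3-[7-methoxy-5-(methoxymethoxy)-2-[4-(methoxymethoxy)phenyl]-4-oxochroman-6-yl]phenyl]-5-(methoxymethoxy)chroman-4-one as the mixture of its four C2/C2'' stereoisomers F5. The (2S,2''S) isomer 31 is taken from it by preparative HPLC on an amylose tris(3,5-dimethylphenylcarbamate) phase. The other isomers are returned to the NaOAc equilibration, which scrambles C2 and C2'' through retro-oxa-Michael opening.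

Step 7. Lithiation may stray to C8'' (between OMe and OBn) or to the benzylic OCH2Ph position with ensuing Wittig rearrangement, the acetal C–H may be attacked, and the hindered aryllithium may deprotonate the Weinreb amide and return 18. The fallback is a phenol-directed electrophilic route instead of metalation; it sets out from 17 and returns at 21. Magnesium-mediated ortho-formylation of phenol 17 (MgCl2, Et3N, paraformaldehyde, MeCN, reflux), which can only reach C4a'', should give 6-(benzyloxy)-3-[5-(1,3-dioxolan-2-yl)-2-methoxyphenyl]-2-hydroxy-4-methoxybenzaldehyde F6. MOM protection (MOMCl, NaH, DMF) gives 6-(benzyloxy)-3-[5-(1,3-dioxolan-2-yl)-2-methoxyphenyl]-4-methoxy-2-(methoxymethoxy)benzaldehyde F7. Addition of MeMgBr (THF, 0 °C) gives racemic 1-[6-(benzyloxy)-3-[5-(1,3-dioxolan-2-yl)-2-methoxyphenyl]-4-methoxy-2-(methoxymethoxy)phenyl]ethan-1-ol F8, and Dess–Martin oxidation (NaHCO3, CH2Cl2) gives 21.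

Further compounds
F1 | step 5 | 2-[5-(1,3-dioxolan-2-yl)-2-methoxyphenyl]-4,4,5,5-tetramethyl-1,3,2-dioxaborolane | COc1ccc(C2OCCO2)cc1B1OC(C)(C)C(C)(C)O1
F2 | step 5 | 1-[2-(benzyloxy)-6-hydroxy-4-methoxyphenyl]ethan-1-one | COc1cc(O)c(C(C)=O)c(OCc2ccccc2)c1
F3 | step 5 | 1-[6-(benzyloxy)-2-hydroxy-3-iodo-4-methoxyphenyl]ethan-1-one | COc1cc(OCc2ccccc2)c(C(C)=O)c(O)c1I
F4 | step 5 | 1-[6-(benzyloxy)-3-iodo-4-methoxy-2-(methoxymethoxy)phenyl]ethan-1-one | COCOc1c(I)c(OC)cc(OCc2ccccc2)c1C(C)=O
F5 | step 13 | 7-methoxy-2-[4-methoxy-3-[7-methoxy-5-(methoxymethoxy)-2-[4-(methoxymethoxy)phenyl]-4-oxochroman-6-yl]phenyl]-5-(methoxymethoxy)chroman-4-one, mixture of the four C2/C2'' stereoisomers | COc1cc(OCOC)c2c(c1)OC(c1ccc(OC)c(-c3c(OC)cc4c(c3OCOC)C(=O)CC(c3ccc(OCOC)cc3)O4)c1)CC2=O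
F6 | step 7 | 6-(benzyloxy)-3-[5-(1,3-dioxolan-2-yl)-2-methoxyphenyl]-2-hydroxy-4-methoxybenzaldehyde | O=Cc1c(O)c(-c2cc(C3OCCO3)ccc2OC)c(OC)cc1OCc1ccccc1
F7 | step 7 | 6-(benzyloxy)-3-[5-(1,3-dioxolan-2-yl)-2-methoxyphenyl]-4-methoxy-2-(methoxymethoxy)benzaldehyde | O=Cc1c(OCOC)c(-c2cc(C3OCCO3)ccc2OC)c(OC)cc1OCc1ccccc1
F8 | step 7 | 1-[6-(benzyloxy)-3-[5-(1,3-dioxolan-2-yl)-2-methoxyphenyl]-4-methoxy-2-(methoxymethoxy)phenyl]ethan-1-ol (racemic) | CC(O)c1c(OCOC)c(-c2cc(C3OCCO3)ccc2OC)c(OC)cc1OCc1ccccc1
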